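**Retrosynthetic overview**

1. Cyclobutane labels: Ca and Cc carry the guaiacyl rings, Cb carries the ester trans to both aryl groups, Cd the ester cis to both. The two alcohol units are C6 epimers of one 2,4,7-trimethyl-octahydrocyclopenta[c]pyridin-6-ol: 6,7-cis (6S) on Cb, 6,7-trans (6R) on Cd.
2. Endgame: benzyl ethers off last; Cb ester by acylation of amino alcohol 23 (retention at C6); Cd ester by Mitsunobu reaction of the same 23 (inversion at C6).
3. Key disconnection: the Ca–aryl and Cc–aryl bonds. The strategy rests on the fact that both aryl groups flank Cd on the face of the Cd carboxyl, with the Cb carboxyl on the other face, so a chelating 8-aminoquinoline amide on Cd of trans-cyclobutane 5 can deliver palladium to both neighbouring CH2 groups in one operation.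
4. Amino alcohol 23: C6–O by ketone reduction, C7 and C7a by hydrogenation and epimerisation, C4 from hydroxy ester 14.
5. Ring order: the cyclobutane is bought (1) and only substituted; the piperidine and cyclopentenone rings of 23 are closed together by a Pauson–Khand reaction of enyne 17 (step 12).

Key step: step 5

Assumption: the SMILES is read as 6S (hydroxyl cis to the C7 methyl) for the Cb-bound unit and 6R for the Cd-bound unit, and trans-3-(methoxycarbonyl)cyclobutane-1-carboxylic acid 1 is taken as a catalogue compound sold as the pure trans isomer, which avoids a cis/trans separation.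

**Route**

Step 1
Reactants: 1 trans-3-(methoxycarbonyl)cyclobutane-1-carboxylic acid
Product: 2 tert-butyl methyl trans-cyclobutane-1,3-dicarboxylate
Conditions: t-BuOC(=NH)CCl3 (2 equiv), BF3·OEt2 (cat.), CH2Cl2/cyclohexane, rt
Reagents that add atoms: tert-butyl 2,2,2-trichloroacetimidate, CC(C)(C)OC(=N)C(Cl)(Cl)Cl
Why: Acid-catalysed esterification by tert-butyl transfer from the trichloroacetimidate converts the free acid into its tert-butyl ester without touching the methyl ester or the trans ring configuration.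

Step 2
Reactants: 2 tert-butyl methyl trans-cyclobutane-1,3-dicarboxylate
Product: 3 trans-3-(tert-butoxycarbonyl)cyclobutane-1-carboxylic acid
Conditions: LiOH·H2O (1.05 equiv), THF/H2O 3:1, 0 °C; 1 M HCl to pH 3
Reagents that add atoms: lithium hydroxide (hydroxide oxygen), [Li+].[OH-]
Why: Saponification by acyl substitution is much faster at the methyl ester than at the tert-butyl ester, and cold hydroxide should not epimerise the ring carbons.

Step 3
Reactants: 3 trans-3-(tert-butoxycarbonyl)cyclobutane-1-carboxylic acid; 4 8-aminoquinoline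
Product: 5 tert-butyl trans-3-(quinolin-8-ylcarbamoyl)cyclobutane-1-carboxylate
Conditions: N-(3-dimethylaminopropyl)-N′-ethylcarbodiimide hydrochloride (EDC·HCl, 1.5 equiv), DMAP (1 equiv), CH2Cl2, rt
Reagents that add atoms: none
Why: Carbodiimide amide coupling with DMAP acyl transfer acylates the weakly nucleophilic aromatic amine and leaves the tert-butyl ester and the trans relationship unchanged.

Step 4
Reactants: 6 4-iodo-2-methoxyphenol
Product: 7 1-(benzyloxy)-4-iodo-2-methoxybenzene
Conditions: BnBr (1.2 equiv), K2CO3 (2 equiv), DMF, rt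
Reagents that add atoms: benzyl bromide, BrCc1ccccc1
Why: Williamson ether synthesis on the phenoxide masks the phenol as a benzyl ether that survives the arylation, peroxide, acid and carbodiimide steps and is removed by hydrogenolysis at the end.

Step 5
Reactants: 5 tert-butyl trans-3-(quinolin-8-ylcarbamoyl)cyclobutane-1-carboxylate; 7 1-(benzyloxy)-4-iodo-2-methoxybenzene
Product: 9 tert-butyl 2,4-bis[4-(benzyloxy)-3-methoxyphenyl]-3-(quinolin-8-ylcarbamoyl)cyclobutane-1-carboxylate (both aryl groups cis to the amide; ester trans; achiral), via monoarylated amide 8 (not isolated)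
Conditions: Pd(OAc)2 (10 mol %), AgOAc (3 equiv), 7 (4 equiv), toluene, 110 °C, sealed tube
Reagents that add atoms: none
Why: The deprotonated amide nitrogen and the quinoline nitrogen of 5 chelate divalent palladium, and acetate-assisted concerted metalation–deprotonation of a ring C–H cis to the amide gives a five-membered palladacycle cis-fused to the cyclobutane; oxidative addition of 7 to give tetravalent palladium and C–C reductive elimination form the Ca–aryl bond with retention, AgOAc takes up iodide, and the cycle repeats at the second methylene of intermediate 8. The closest known reaction type is the 8-aminoquinoline-directed palladium-catalysed methylene arylation of cyclobutanecarboxamides with aryl iodides, which is known to run twice to all-cis 2,4-diaryl amides. No ring closes in this step; two C–C bonds are made on a ring that is already in place. The new stereocentres Ca and Cc are controlled by the Cd amide, because the cis-fused palladacycle can hand the aryl group only to the face that carries the directing group. The step needs both aryl groups cis to the Cd amide and trans to the Cb ester, and the trans arrangement in 5 secures this: both C–H bonds cis to the amide are open, the tert-butyl ester sits on the far face, and the tertiary Cb–H would need a strained bridged palladacycle. Because 9 keeps the mirror plane through Cb and Cd, no enantiocontrol is required.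

Step 6
Reactants: 9 tert-butyl 2,4-bis[4-(benzyloxy)-3-methoxyphenyl]-3-(quinolin-8-ylcarbamoyl)cyclobutane-1-carboxylate
Product: 10 tert-butyl 2,4-bis[4-(benzyloxy)-3-methoxyphenyl]-3-[(tert-butoxycarbonyl)(quinolin-8-yl)carbamoyl]cyclobutane-1-carboxylate
Conditions: Boc2O (4 equiv), DMAP (2 equiv), MeCN, 60 °C
Reagents that add atoms: di-tert-butyl dicarbonate, CC(C)(C)OC(=O)OC(=O)OC(C)(C)C
Why: DMAP-catalysed N-acylation of the secondary amide gives a twisted N-acyl carbamate whose ring-side carbonyl is activated for mild cleavage, without any base strong enough to remove Cd–H.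

Step 7
Reactants: 10 tert-butyl 2,4-bis[4-(benzyloxy)-3-methoxyphenyl]-3-[(tert-butoxycarbonyl)(quinolin-8-yl)carbamoyl]cyclobutane-1-carboxylate
Product: 11 2,4-bis[4-(benzyloxy)-3-methoxyphenyl]-3-(tert-butoxycarbonyl)cyclobutane-1-carboxylic acid (acid on Cd cis to both aryl groups; tert-butyl ester on Cb trans)
Conditions: LiOH·H2O (2 equiv), 30 % H2O2 (5 equiv), THF/H2O 3:1, 0 °C; Na2SO3; 1 M HCl to pH 3
Reagents that add atoms: hydrogen peroxide, OO
Why: Hydroperoxide, a weakly basic but strongly nucleophilic anion, attacks the ring-side acyl carbon of the activated imide (acyl substitution), so the auxiliary leaves as its carbamate at 0 °C under conditions that should neither epimerise the congested Cd centre nor cleave the tert-butyl ester or the benzyl ethers.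

Step 8
Reactants: 12 but-2-yn-1-amine hydrochloride
Product: 13 N-(but-2-yn-1-yl)-4-methylbenzenesulfonamide
Conditions: TsCl (1.05 equiv), Et3N (2.2 equiv), CH2Cl2, 0 °C → rt
Reagents that add atoms: 4-methylbenzenesulfonyl chloride, Cc1ccc(cc1)S(Cl)(=O)=O
Why: N-Sulfonylation of the primary amine gives a sulfonamide whose remaining N–H is acidic enough to serve as the Mitsunobu nucleophile and which tethers well in cobalt-mediated enyne cyclisation.

Step 9
Reactants: 14 methyl (S)-3-hydroxy-2-methylpropanoate; 13 N-(but-2-yn-1-yl)-4-methylbenzenesulfonamide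
Product: 15 methyl (S)-3-[N-(but-2-yn-1-yl)-4-methylbenzenesulfonamido]-2-methylpropanoate
Conditions: PPh3 (1.3 equiv), DIAD (1.3 equiv), THF, 0 °C → rt
Reagents that add atoms: none
Why: Mitsunobu N-alkylation of the sulfonamide by the primary alcohol forms the C3–N bond at a carbon that is not stereogenic, so the methyl-bearing stereocentre is carried through unchanged.

Step 10
Reactants: 15 methyl (S)-3-[N-(but-2-yn-1-yl)-4-methylbenzenesulfonamido]-2-methylpropanoate
Product: 16 (S)-N-(but-2-yn-1-yl)-4-methyl-N-(2-methyl-3-oxopropyl)benzenesulfonamide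
Conditions: i-Bu2AlH (1.1 equiv), CH2Cl2, −78 °C; MeOH, aq. potassium sodium tartrate; used crude at once
Reagents that add atoms: none
Why: Partial ester reduction with the aluminium hydride at −78 °C stops at the tetrahedral aluminium hemiacetal, which releases the aldehyde only on work-up, and immediate use limits enolisation of the alpha-stereocentre.

Step 11
Reactants: 16 (S)-N-(but-2-yn-1-yl)-4-methyl-N-(2-methyl-3-oxopropyl)benzenesulfonamide
Product: 17 (R)-N-(but-2-yn-1-yl)-4-methyl-N-(2-methylbut-3-en-1-yl)benzenesulfonamide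
Conditions: Ph3PCH3Br (1.5 equiv), KN(SiMe3)2 (1.4 equiv), THF, −78 → 0 °C
Reagents that add atoms: methyltriphenylphosphonium bromide, C[P+](c1ccccc1)(c1ccccc1)c1ccccc1.[Br-]
Why: Wittig methylenation with the unstabilised ylide at low temperature should add to the aldehyde faster than it enolises it, giving the vinyl group with the stereocentre intact (the descriptor changes from S to R only through the priority rules).

Step 12
Reactants: 17 (R)-N-(but-2-yn-1-yl)-4-methyl-N-(2-methylbut-3-en-1-yl)benzenesulfonamide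
Product: 18 (4R,4aR)-4,7-dimethyl-2-(4-methylbenzenesulfonyl)-1,2,3,4,4a,5-hexahydro-6H-cyclopenta[c]pyridin-6-one
Conditions: Co2(CO)8 (10 mol %), tetramethylthiourea (60 mol %), CO (1 atm), toluene, 70 °C
Reagents that add atoms: carbon monoxide, [C-]#[O+]
Why: The intramolecular Pauson–Khand reaction (alkyne, alkene and CO joined on cobalt) closes the piperidine and the cyclopentenone together, and the C4 methyl should sit pseudo-equatorial in the chair-like alkene-insertion transition state, which sets C4a with its hydrogen cis to the C4 methyl.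

Step 13
Reactants: 18 (4R,4aR)-4,7-dimethyl-2-(4-methylbenzenesulfonyl)-1,2,3,4,4a,5-hexahydro-6H-cyclopenta[c]pyridin-6-one
Product: 20 (4R,4aR,7R,7aS)-4,7-dimethyl-2-(4-methylbenzenesulfonyl)octahydro-6H-cyclopenta[c]pyridin-6-one (cis-fused; 7-methyl trans to C1), via 7-epi ketone 19 (not isolated)
Conditions: H2 (4 atm), 10 % Pd/C, MeOH, rt; filter; K2CO3 (0.5 equiv), MeOH, 40 °C
Reagents that add atoms: none
Why: Heterogeneous syn hydrogenation should add to the enone from the face of H-4a (the other face is covered by C3 and C4 of the piperidine), giving the cis ring fusion with the 7-methyl cis to C1, and base equilibration through the enolate then moves the 7-methyl to the more stable position trans to C1.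

Step 14
Reactants: 20 (4R,4aR,7R,7aS)-4,7-dimethyl-2-(4-methylbenzenesulfonyl)octahydro-6H-cyclopenta[c]pyridin-6-one
Product: 21 (4R,4aR,6S,7R,7aS)-4,7-dimethyl-2-(4-methylbenzenesulfonyl)octahydro-1H-cyclopenta[c]pyridin-6-ol
Conditions: LiBH(s-Bu)3 (1.3 equiv), THF, −78 °C; H2O
Reagents that add atoms: none
Why: Ketone reduction with the bulky trialkylborohydride should, as with 2-alkylcyclopentanones, deliver hydride anti to the adjacent C7 methyl and so place the new hydroxyl cis to that methyl (6S).

Step 15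
Reactants: 21 (4R,4aR,6S,7R,7aS)-4,7-dimethyl-2-(4-methylbenzenesulfonyl)octahydro-1H-cyclopenta[c]pyridin-6-ol
Product: 22 (4R,4aR,6S,7R,7aS)-4,7-dimethyloctahydro-1H-cyclopenta[c]pyridin-6-ol
Conditions: Na, naphthalene (NaC10H8, 6 equiv), DME, −78 °C; H2O
Reagents that add atoms: none
Why: Single-electron reductive cleavage of the S–N bond by sodium naphthalenide frees the secondary amine without touching any stereocentre, the hydroxyl being carried as its inert alkoxide.

Step 16
Reactants: 22 (4R,4aR,6S,7R,7aS)-4,7-dimethyloctahydro-1H-cyclopenta[c]pyridin-6-ol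
Product: 23 (4R,4aR,6S,7R,7aS)-2,4,7-trimethyloctahydro-1H-cyclopenta[c]pyridin-6-ol
Conditions: 37 % aq. CH2O (3 equiv), NaBH(OAc)3 (2 equiv), AcOH (1 equiv), MeCN, rt
Reagents that add atoms: formaldehyde, C=O
Why: Reductive amination (iminium formation, then hydride transfer from the acetoxyborohydride) methylates the secondary amine selectively and leaves the secondary alcohol free.

Step 17
Reactants: 11 2,4-bis[4-(benzyloxy)-3-methoxyphenyl]-3-(tert-butoxycarbonyl)cyclobutane-1-carboxylic acid; 23 (4R,4aR,6S,7R,7aS)-2,4,7-trimethyloctahydro-1H-cyclopenta[c]pyridin-6-ol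
Product: 24 tert-butyl (4R,4aR,6R,7R,7aS)-2,4,7-trimethyloctahydro-1H-cyclopenta[c]pyridin-6-yl 2,4-bis[4-(benzyloxy)-3-methoxyphenyl]cyclobutane-1,3-dicarboxylate (amino-alcohol ester on Cd, cis to both aryl groups; tert-butyl ester on Cb)
Conditions: PPh3 (2 equiv), DIAD (2 equiv), 23 (1.5 equiv), THF, 0 °C → rt
Reagents that add atoms: none
Why: In this Mitsunobu esterification the Cd carboxylate displaces the oxyphosphonium group at C6 by SN2 from the face anti to the C7 methyl, so C6 is inverted (6S to 6R) and the ester oxygen ends trans to the C7 methyl, while the shielded Cd carbonyl is never activated and Cd cannot epimerise.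

Step 18
Reactants: 24 tert-butyl (4R,4aR,6R,7R,7aS)-2,4,7-trimethyloctahydro-1H-cyclopenta[c]pyridin-6-yl 2,4-bis[4-(benzyloxy)-3-methoxyphenyl]cyclobutane-1,3-dicarboxylate
Product: 25 2,4-bis[4-(benzyloxy)-3-methoxyphenyl]-3-{[(4R,4aR,6R,7R,7aS)-2,4,7-trimethyloctahydro-1H-cyclopenta[c]pyridin-6-yl]oxycarbonyl}cyclobutane-1-carboxylic acid (free acid on Cb)
Conditions: CF3CO2H/CH2Cl2 1:4, 0 °C → rt; pH 7 buffer
Reagents that add atoms: none
Why: Acidolysis of the tert-butyl ester with loss of isobutene frees the Cb acid, while the secondary alkyl ester, the aryl benzyl ethers and the protonated amine should be stable to cold dilute trifluoroacetic acid.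

Step 19
Reactants: 25 2,4-bis[4-(benzyloxy)-3-methoxyphenyl]-3-{[(4R,4aR,6R,7R,7aS)-2,4,7-trimethyloctahydro-1H-cyclopenta[c]pyridin-6-yl]oxycarbonyl}cyclobutane-1-carboxylic acid; 23 (4R,4aR,6S,7R,7aS)-2,4,7-trimethyloctahydro-1H-cyclopenta[c]pyridin-6-ol
Product: 26 bis(O-benzyl) ether of the target: Cb ester of the 6S alcohol, Cd ester of the 6R alcohol
Conditions: EDC·HCl (2 equiv), DMAP (1.5 equiv), 23 (1.5 equiv), CH2Cl2, rt
Reagents that add atoms: none
Why: Steglich esterification forms the Cb ester by attack of the C6 hydroxyl on the activated acyl carbon, so C6 keeps its configuration (6S), and the Cb acid, trans to both aryl groups, is the accessible and thermodynamically preferred epimer.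

Step 20
Reactants: 26 bis(O-benzyl) ether of the target
Product: 27 CNP0283097.4 (target)
Conditions: H2 (1 atm), 20 % Pd(OH)2/C, MeOH/EtOAc, rt
Reagents that add atoms: none
Why: Catalytic hydrogenolysis cleaves the two aryl benzyl ethers to the free guaiacyl phenols without affecting the esters, the tertiary amines or the cyclobutane.

**Compound list**

1 | trans-3-(methoxycarbonyl)cyclobutane-1-carboxylic acid | COC(=O)[C@@H]1C[C@@H](C(=O)O)C1 | starting material
2 | tert-butyl methyl trans-cyclobutane-1,3-dicarboxylate | COC(=O)[C@@H]1C[C@@H](C(=O)OC(C)(C)C)C1 | intermediate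
3 | trans-3-(tert-butoxycarbonyl)cyclobutane-1-carboxylic acid | OC(=O)[C@@H]1C[C@@H](C(=O)OC(C)(C)C)C1 | intermediate
4 | 8-aminoquinoline | Nc1cccc2cccnc12 | starting material
5 | tert-butyl trans-3-(quinolin-8-ylcarbamoyl)cyclobutane-1-carboxylate | O=C(Nc1cccc2cccnc12)[C@@H]1C[C@@H](C(=O)OC(C)(C)C)C1 | intermediate
6 | 4-iodo-2-methoxyphenol | COc1cc(I)ccc1O | starting material
7 | 1-(benzyloxy)-4-iodo-2-methoxybenzene | COc1cc(I)ccc1OCc1ccccc1 | intermediate
8 | tert-butyl 2-[4-(benzyloxy)-3-methoxyphenyl]-3-(quinolin-8-ylcarbamoyl)cyclobutane-1-carboxylate (aryl cis to amide, trans to ester; racemic, one enantiomer drawn) | COc1cc([C@@H]2[C@@H](C(=O)OC(C)(C)C)C[C@@H]2C(=O)Nc2cccc3cccnc23)ccc1OCc1ccccc1 | intermediate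
9 | tert-butyl 2,4-bis[4-(benzyloxy)-3-methoxyphenyl]-3-(quinolin-8-ylcarbamoyl)cyclobutane-1-carboxylate (aryls cis to amide, trans to ester) | COc1cc([C@@H]2[C@@H](C(=O)OC(C)(C)C)[C@H](c3ccc(OCc4ccccc4)c(OC)c3)[C@@H]2C(=O)Nc2cccc3cccnc23)ccc1OCc1ccccc1 | intermediate
10 | tert-butyl 2,4-bis[4-(benzyloxy)-3-methoxyphenyl]-3-[(tert-butoxycarbonyl)(quinolin-8-yl)carbamoyl]cyclobutane-1-carboxylate | COc1cc([C@@H]2[C@@H](C(=O)OC(C)(C)C)[C@H](c3ccc(OCc4ccccc4)c(OC)c3)[C@@H]2C(=O)N(C(=O)OC(C)(C)C)c2cccc3cccnc23)ccc1OCc1ccccc1 | intermediate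
11 | 2,4-bis[4-(benzyloxy)-3-methoxyphenyl]-3-(tert-butoxycarbonyl)cyclobutane-1-carboxylic acid (acid cis to both aryls) | COc1cc([C@@H]2[C@@H](C(=O)OC(C)(C)C)[C@H](c3ccc(OCc4ccccc4)c(OC)c3)[C@@H]2C(=O)O)ccc1OCc1ccccc1 | intermediate
12 | but-2-yn-1-amine hydrochloride | CC#CCN.Cl | starting material
13 | N-(but-2-yn-1-yl)-4-methylbenzenesulfonamide | CC#CCNS(=O)(=O)c1ccc(C)cc1 | intermediate
14 | methyl (S)-3-hydroxy-2-methylpropanoate | COC(=O)[C@@H](C)CO | starting material
15 | methyl (S)-3-[N-(but-2-yn-1-yl)-4-methylbenzenesulfonamido]-2-methylpropanoate | COC(=O)[C@@H](C)CN(CC#CC)S(=O)(=O)c1ccc(C)cc1 | intermediate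
16 | (S)-N-(but-2-yn-1-yl)-4-methyl-N-(2-methyl-3-oxopropyl)benzenesulfonamide | O=C[C@@H](C)CN(CC#CC)S(=O)(=O)c1ccc(C)cc1 | intermediate
17 | (R)-N-(but-2-yn-1-yl)-4-methyl-N-(2-methylbut-3-en-1-yl)benzenesulfonamide | C=C[C@@H](C)CN(CC#CC)S(=O)(=O)c1ccc(C)cc1 | intermediate
18 | (4R,4aR)-4,7-dimethyl-2-(4-methylbenzenesulfonyl)-1,2,3,4,4a,5-hexahydro-6H-cyclopenta[c]pyridin-6-one | O=C1C[C@H]2C(CN(S(=O)(=O)c3ccc(C)cc3)C[C@@H]2C)=C1C | intermediate
19 | (4R,4aR,7S,7aS)-4,7-dimethyl-2-(4-methylbenzenesulfonyl)octahydro-6H-cyclopenta[c]pyridin-6-one (7-methyl cis to C1) | O=C1C[C@H]2[C@H](CN(S(=O)(=O)c3ccc(C)cc3)C[C@@H]2C)[C@@H]1C | intermediate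
20 | (4R,4aR,7R,7aS)-4,7-dimethyl-2-(4-methylbenzenesulfonyl)octahydro-6H-cyclopenta[c]pyridin-6-one (7-methyl trans to C1) | O=C1C[C@H]2[C@H](CN(S(=O)(=O)c3ccc(C)cc3)C[C@@H]2C)[C@H]1C | intermediate
21 | (4R,4aR,6S,7R,7aS)-4,7-dimethyl-2-(4-methylbenzenesulfonyl)octahydro-1H-cyclopenta[c]pyridin-6-ol | O[C@H]1C[C@H]2[C@H](CN(S(=O)(=O)c3ccc(C)cc3)C[C@@H]2C)[C@H]1C | intermediate
22 | (4R,4aR,6S,7R,7aS)-4,7-dimethyloctahydro-1H-cyclopenta[c]pyridin-6-ol | O[C@H]1C[C@H]2[C@H](CNC[C@@H]2C)[C@H]1C | intermediate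
23 | (4R,4aR,6S,7R,7aS)-2,4,7-trimethyloctahydro-1H-cyclopenta[c]pyridin-6-ol (hydroxyl cis to the C7 methyl) | O[C@H]1C[C@H]2[C@H](CN(C)C[C@@H]2C)[C@H]1C | intermediate
24 | tert-butyl (4R,4aR,6R,7R,7aS)-2,4,7-trimethyloctahydro-1H-cyclopenta[c]pyridin-6-yl 2,4-bis[4-(benzyloxy)-3-methoxyphenyl]cyclobutane-1,3-dicarboxylate | COc1cc([C@@H]2[C@@H](C(=O)OC(C)(C)C)[C@H](c3ccc(OCc4ccccc4)c(OC)c3)[C@@H]2C(=O)O[C@@H]2C[C@H]3[C@H](CN(C)C[C@@H]3C)[C@H]2C)ccc1OCc1ccccc1 | intermediate
25 | 2,4-bis[4-(benzyloxy)-3-methoxyphenyl]-3-{[(4R,4aR,6R,7R,7aS)-2,4,7-trimethyloctahydro-1H-cyclopenta[c]pyridin-6-yl]oxycarbonyl}cyclobutane-1-carboxylic acid | COc1cc([C@@H]2[C@@H](C(=O)O)[C@H](c3ccc(OCc4ccccc4)c(OC)c3)[C@@H]2C(=O)O[C@@H]2C[C@H]3[C@H](CN(C)C[C@@H]3C)[C@H]2C)ccc1OCc1ccccc1 | intermediate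
26 | bis(O-benzyl) ether of the target (Cb ester of the 6S alcohol, Cd ester of the 6R alcohol) | COc1cc([C@@H]2[C@@H](C(=O)O[C@H]3C[C@H]4[C@H](CN(C)C[C@@H]4C)[C@H]3C)[C@H](c3ccc(OCc4ccccc4)c(OC)c3)[C@@H]2C(=O)O[C@@H]2C[C@H]3[C@H](CN(C)C[C@@H]3C)[C@H]2C)ccc1OCc1ccccc1 | intermediate
27 | CNP0283097.4 | COc1cc([C@@H]2[C@@H](C(=O)O[C@H]3C[C@H]4[C@H](CN(C)C[C@@H]4C)[C@H]3C)[C@H](c3ccc(O)c(OC)c3)[C@@H]2C(=O)O[C@@H]2C[C@H]3[C@H](CN(C)C[C@@H]3C)[C@H]2C)ccc1O | target

**Step count and risks**

Total steps: 20. Longest linear sequence: 13 steps (steps 8 to 16 to amino alcohol 23, then steps 17 to 20).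

Step 5 (twofold C–H arylation). The second C–H activation may lag behind the first, so that mono- and diarylated amides and decomposition products of the hot silver/palladium mixture build up together.

Step 14 (ketone reduction). Hydride delivery may show poor facial selectivity, since the convex face carries the C7 methyl and the concave face the piperidine ring. The fallback is stereoconvergent and sets out from 20.
- Reduction with NaBH4 (MeOH, 0 °C) would give 21 together with its C6 epimer, (4R,4aR,6R,7R,7aS)-4,7-dimethyl-2-(4-methylbenzenesulfonyl)octahydro-1H-cyclopenta[c]pyridin-6-ol F1; the two are separated and 21 is taken on.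
- F1 would be inverted by a Mitsunobu reaction with 4-nitrobenzoic acid (PPh3, DIAD, toluene) to the 6S ester, (4R,4aR,6S,7R,7aS)-4,7-dimethyl-2-(4-methylbenzenesulfonyl)octahydro-1H-cyclopenta[c]pyridin-6-yl 4-nitrobenzoate F2.
- Methanolysis (K2CO3, MeOH) returns to the route at 21.

Step 17 (Mitsunobu esterification at Cd). The activated alcohol may eliminate to the cyclopentene, or the shielded Cd carboxylate may fail to displace the oxyphosphonium group. The fallback moves the inversion off the hindered acid and sets out from 23 and 11.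
- Alcohol 23 would be inverted with the small, more acidic 4-nitrobenzoic acid (PPh3, DIAD, THF) to (4R,4aR,6R,7R,7aS)-2,4,7-trimethyloctahydro-1H-cyclopenta[c]pyridin-6-yl 4-nitrobenzoate F3.
- Methanolysis (K2CO3, MeOH) gives the 6,7-trans amino alcohol, (4R,4aR,6R,7R,7aS)-2,4,7-trimethyloctahydro-1H-cyclopenta[c]pyridin-6-ol F4.
- Acid 11 would be converted under neutral conditions (1-chloro-N,N,2-trimethylprop-1-en-1-amine, CH2Cl2, 0 °C) into its acid chloride, 2,4-bis[4-(benzyloxy)-3-methoxyphenyl]-3-(tert-butoxycarbonyl)cyclobutane-1-carbonyl chloride F5.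
- Acylation of F4 with F5 (pyridine, DMAP, 0 °C → rt) proceeds with retention at C6 and returns to the route at 24.

Further compounds
F1 | step 14 | (4R,4aR,6R,7R,7aS)-4,7-dimethyl-2-(4-methylbenzenesulfonyl)octahydro-1H-cyclopenta[c]pyridin-6-ol | O[C@@H]1C[C@H]2[C@H](CN(S(=O)(=O)c3ccc(C)cc3)C[C@@H]2C)[C@H]1C
F2 | step 14 | (4R,4aR,6S,7R,7aS)-4,7-dimethyl-2-(4-methylbenzenesulfonyl)octahydro-1H-cyclopenta[c]pyridin-6-yl 4-nitrobenzoate | O=C(O[C@H]1C[C@H]2[C@H](CN(S(=O)(=O)c3ccc(C)cc3)C[C@@H]2C)[C@H]1C)c1ccc(cc1)[N+](=O)[O-]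
F3 | step 17 | (4R,4aR,6R,7R,7aS)-2,4,7-trimethyloctahydro-1H-cyclopenta[c]pyridin-6-yl 4-nitrobenzoate | O=C(O[C@@H]1C[C@H]2[C@H](CN(C)C[C@@H]2C)[C@H]1C)c1ccc(cc1)[N+](=O)[O-]
F4 | step 17 | (4R,4aR,6R,7R,7aS)-2,4,7-trimethyloctahydro-1H-cyclopenta[c]pyridin-6-ol | O[C@@H]1C[C@H]2[C@H](CN(C)C[C@@H]2C)[C@H]1C
F5 | step 17 | 2,4-bis[4-(benzyloxy)-3-methoxyphenyl]-3-(tert-butoxycarbonyl)cyclobutane-1-carbonyl chloride | COc1cc([C@@H]2[C@@H](C(=O)OC(C)(C)C)[C@H](c3ccc(OCc4ccccc4)c(OC)c3)[C@@H]2C(=O)Cl)ccc1OCc1ccccc1
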